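**Retrosynthetic overview**
1. Cut the C15–O ester: a 3‑O‑silylated ent‑labda‑7,13E‑diene‑3,15‑diol plus 32‑silyloxydotriacontanoic acid, the latter from two C16 pieces by Wittig olefination (C16=C17) and hydrogenation.
2. Side chain: C13=C14 and C15 by carboalumination–hydroxymethylation of a butynyl arm on C9; C9–C11 by 1,2‑addition to a C9 enone, then oxidative 1,3‑transposition to C7, reduction and reductive 1,3‑transposition (sets H‑9 and C7=C8).
3. Ring A: one‑pot three‑component Michael–Michael–Dieckmann annulation on the enone of 6‑methyl‑(S)‑carvone, forming C4–C5 (isobutyrate enolate), C10–C1 (acrylate) and finally the ring‑closing C2–C3 bond.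
4. Enabling feature: the only oxygen of ring A sits on C3, between the quaternary C4 (gem‑dimethyl C18/C19) and the C2 methylene. C3–C4 is therefore a latent isobutyrate, C1–C2 a latent acrylate, and C5/C10 (with C20) are the β/α carbons of carvone's enone; the ring carbon carrying carvone's isopropenyl group becomes C7 and is excised afterwards as C7=C8.
5. Ring order: ring B is carvone's ring (chiral pool); ring A is closed second, in the key step.

Key step: step 2

Remark: labdane numbering is used for the decalin atoms of all intermediates (methyls on C4 ×2, C8, C10). Compounds 3 and 7–13 are carried as C8 epimer mixtures, 9 also as a C2 epimer/enol mixture and 17 with undefined C9, because these centres are erased later; their SMILES leave those centres open. Starting materials 1, 4, 5, 15, 26 and 28 are assumed commercial.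

**Step 1**
Reactants: 1 (S)-(+)-carvone
Product: 3 6-methylcarvone [(5S)-2,6-dimethyl-5-(prop-1-en-2-yl)cyclohex-2-en-1-one; both C6 epimers], via lithium dienolate of carvone 2 (not isolated)
Conditions: LiN(iPr)2, THF, −78 °C; MeI, −78 → 0 °C
Reagents that add atoms: iodomethane, CI
Why: Kinetic α′‑deprotonation gives the cross‑conjugated dienolate 2, whose C‑methylation (enolate alkylation) installs the future C17 on the future C8; the new centre forms as an epimer mixture, which is tolerated because this carbon becomes sp2 in step 6 and because the methyl blocks an unwanted Claisen sink in step 2.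

**Step 2**
Reactants: 3 6-methylcarvone; 4 methyl 2-methylpropanoate; 5 methyl acrylate
Product: 9 methyl 7-isopropenyl-4,4,8,10-tetramethyl-3,9-dioxo-trans-decalin-2-carboxylate (H-5 anti to CH3-10; isopropenyl cis to H-5), via lithium enolate of methyl isobutyrate 6 (not isolated), via lithium enolate of the 1,4-adduct 7 (not isolated), via acyclic ester enolate 8 (not isolated)
Conditions: 4, LiN(iPr)2, THF, −78 °C; 3, −78 → −20 °C; 5 (1.05 equiv, slow addition), −78 → 25 °C, then 45 °C; AcOH
Reagents that add atoms: none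
Why: Conjugate addition of enolate 6 to the enone of 3 forms C4–C5 (the kinetic 1,2‑aldolate of this hindered ketone should revert on warming, so the 1,4‑adduct 7 accumulates), the regiodefined enolate 7 adds through C10 to methyl acrylate to form C10–C1, and the ester enolate 8 closes ring A by Claisen attack of C2 on the C3 ester carbonyl with loss of methoxide, the product resting as its β‑keto ester enolate until the acidic quench. The closest known reaction type is the one‑pot Michael–Michael–ring‑closure (MIMIRC) sequence of lithium enolates, ended here by a Dieckmann condensation as in the classical double Michael–Dieckmann route to 4,4‑disubstituted cyclohexanones. Ring A closes in the 6‑(enolexo)‑exo‑trig mode and should be trans‑fused because the C4 and C1 arms are trans‑diequatorial on ring B. C5 is set in the first Michael addition by axial attack anti to the isopropenyl group on C7, and C10 in the second by attack of the acrylate anti to the bulky C5 substituent, so carvone's single stereocentre controls both; C2 is epimerisable and is lost in step 3. The step needs 1,4‑ over 1,2‑selectivity, secured by the reversibility of the aldolate and the α,α‑disubstituted donor, and retention of the enolate position in 7, secured by the aprotic low‑temperature protocol. Claisen closure of a C8 ketone enolate onto the acrylate‑derived ester is no sink, because the C8 methyl makes that β‑diketone non‑enolisable and reversible, whereas the wanted β‑keto ester is deprotonated irreversibly.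

**Step 3**
Reactants: 9 β-keto ester
Product: 10 7-isopropenyl-4,4,8,10-tetramethyl-trans-decalin-3,9-dione
Conditions: LiCl, H2O, DMSO, 150 °C
Reagents that add atoms: none
Why: Krapcho dealkoxycarbonylation (chloride attack on the O‑methyl group, loss of CO2, protonation by water) should remove the temporary activating ester from C2 under near‑neutral conditions that leave the isopropenyl group and both ketones untouched; no stereocentre is created.

**Step 4**
Reactants: 10 dione
Product: 11 3-hydroxy-7-isopropenyl-4,4,8,10-tetramethyl-trans-decalin-9-one (OH equatorial and cis to CH3-10)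
Conditions: NaBH4, MeOH/CH2Cl2, −20 °C
Reagents that add atoms: none
Why: Chemoselective borohydride reduction of the C3 ketone, because the C9 carbonyl is shielded by the quaternary C10 and the tertiary C8, with hydride arriving on the face away from the axial C10 and C4 methyl groups so that the equatorial alcohol (the 3R centre of the target) is set, as in reductions of 4,4‑dimethyl‑3‑oxo terpenoids.

**Step 5**
Reactants: 11 hydroxy ketone
Product: 12 3-[(tert-butyldimethylsilyl)oxy]-7-isopropenyl-4,4,8,10-tetramethyl-trans-decalin-9-one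
Conditions: TBSOTf, 2,6-lutidine, CH2Cl2, −78 → 0 °C
Reagents that add atoms: tert-butyldimethylsilyl trifluoromethanesulfonate, CC(C)(C)[Si](C)(C)OS(=O)(=O)C(F)(F)F
Why: Silyl triflate silylation of the hindered secondary alcohol protects O3 against the oxidants of steps 6 and 8 and the organometallics of steps 7 and 12; no stereocentre is affected.

**Step 6**
Reactants: 12 silyl ether
Product: 14 3-[(tert-butyldimethylsilyl)oxy]-4,4,8,10-tetramethyl-trans-decal-7-en-9-one, via α-methoxy hydroperoxide 13 (not isolated)
Conditions: O3, CH2Cl2/MeOH, −78 °C; then FeSO4·7H2O, Cu(OAc)2·H2O, MeOH, −20 → 23 °C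
Reagents that add atoms: none
Why: Ozonolysis in methanol converts the isopropenyl group into the α‑methoxy hydroperoxide 13, FeSO4 reduces it to an alkoxy radical that fragments with loss of methyl acetate, and Cu(OAc)2 oxidises the C7 radical with loss of H‑8 to the conjugated enone (oxidative dealkenylation by alkoxy‑radical β‑scission), so the spent stereocontrol element is excised and both C8 epimers converge on one compound.

**Step 7**
Reactants: 14 enone; 15 (4-bromobut-1-yn-1-yl)trimethylsilane
Product: 17 3-[(tert-butyldimethylsilyl)oxy]-4,4,8,10-tetramethyl-9-[4-(trimethylsilyl)but-3-yn-1-yl]-trans-decal-7-en-9-ol, via Grignard reagent 16 (not isolated)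
Conditions: 15, Mg, THF, 23 °C; anhydrous CeCl3, THF, −78 °C; 14, −78 → 0 °C; H2O
Reagents that add atoms: none
Why: CeCl3‑promoted 1,2‑addition of the Grignard reagent 16 to the hindered enone carbonyl, the Lewis acid suppressing γ‑deprotonation and conjugate addition, should form the C9–C11 bond; the configuration of the new carbinol centre is irrelevant because C9 becomes sp2 in step 8.

**Step 8**
Reactants: 17 tertiary allylic alcohol
Product: 18 3-[(tert-butyldimethylsilyl)oxy]-4,4,8,10-tetramethyl-9-[4-(trimethylsilyl)but-3-yn-1-yl]-trans-decal-8-en-7-one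
Conditions: [C5H5NH][CrO3Cl], 4 Å molecular sieves, CH2Cl2, 23 °C
Reagents that add atoms: pyridinium chlorochromate, [O-][Cr](=O)(=O)Cl.c1cc[nH+]cc1
Why: Oxidative 1,3‑transposition of the tertiary allylic alcohol (Babler–Dauben oxidation via the chromate ester, [3,3]‑shift of chromium to C7 and oxidation) should deliver the C7 ketone with the double bond at C8=C9; no stereocentre is formed.

**Step 9**
Reactants: 18 transposed enone
Product: 19 the corresponding decal-8-en-7-ol (OH pseudo-equatorial and cis to CH3-10)
Conditions: NaBH4, CeCl3·7H2O, MeOH, −40 °C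
Reagents that add atoms: none
Why: Luche 1,2‑reduction of the enone, with pseudo‑axial hydride delivery to C7 from the face opposite to the C10 methyl, should give the pseudo‑equatorial allylic alcohol whose hydroxyl is cis to the C10 methyl.

**Step 10**
Reactants: 19 allylic alcohol
Product: 22 3-[(tert-butyldimethylsilyl)oxy]-4,4,8,10-tetramethyl-9-[4-(trimethylsilyl)but-3-yn-1-yl]-trans-decal-7-ene (H-9 trans to CH3-10), via N-allyl sulfonylhydrazine 20 (not isolated), via allylic diazene 21 (not isolated)
Conditions: 2-nitrobenzenesulfonylhydrazide, PPh3, diethyl azodicarboxylate, THF, −30 °C; then 23 °C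
Reagents that add atoms: none
Why: Mitsunobu displacement by 2‑nitrobenzenesulfonylhydrazide inverts C7, loss of 2‑nitrobenzenesulfinic acid gives the allylic diazene 21, and its retro‑ene loss of N2 delivers hydrogen suprafacially to C9 (reductive 1,3‑transposition of an allylic alcohol), which sets C9 with H trans and the side chain cis to the C10 methyl and places the alkene at C7=C8.

**Step 11**
Reactants: 22 silyl alkyne
Product: 23 9-(but-3-yn-1-yl)-3-[(tert-butyldimethylsilyl)oxy]-4,4,8,10-tetramethyl-trans-decal-7-ene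
Conditions: K2CO3 (cat.), MeOH, 23 °C
Reagents that add atoms: none
Why: Carbonate‑catalysed methanolysis cleaves only the alkynyl C–Si bond (protiodesilylation), the secondary silyl ether being stable; no stereocentre is affected.

**Step 12**
Reactants: 23 terminal alkyne
Product: 25 (3R,5S,9R,10S,13E)-3-[(tert-butyldimethylsilyl)oxy]labda-7,13-dien-15-ol, via alkenyldimethylalane 24 (not isolated)
Conditions: Me3Al, Cp2ZrCl2 (cat.), CH2Cl2, 0 → 23 °C; n-BuLi, THF, −78 °C; (CH2O)n, −78 → 23 °C; aqueous work-up
Reagents that add atoms: trimethylaluminium, C[Al](C)C; paraformaldehyde (as formaldehyde), C=O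
Why: Zirconium‑catalysed syn‑carboalumination of the terminal alkyne (Negishi carboalumination) places methyl on C13 and aluminium on C14, and the derived alkenylaluminate adds to formaldehyde with retention of geometry, which fixes the 13E trisubstituted allylic alcohol; the C7=C8 alkene is inert.

**Step 13**
Reactants: 26 16-bromohexadecanoic acid
Product: 27 (15-carboxypentadecyl)triphenylphosphonium bromide
Conditions: PPh3, MeCN, reflux
Reagents that add atoms: triphenylphosphine, c1ccc(cc1)P(c1ccccc1)c1ccccc1
Why: SN2 quaternisation of triphenylphosphine by the primary bromide (phosphonium salt formation).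

**Step 14**
Reactants: 28 hexadecane-1,16-diol
Product: 29 16-[(tert-butyldimethylsilyl)oxy]hexadecan-1-ol
Conditions: NaH (1 equiv), THF, 23 °C; TBSCl
Reagents that add atoms: tert-butyldimethylsilyl chloride, CC(C)(C)[Si](C)(C)Cl
Why: Monosilylation of the symmetric diol through its monosodium alkoxide (O‑silylation), which favours the mono‑ether because the sparingly soluble monoalkoxide is silylated before a second deprotonation.

**Step 15**
Reactants: 29 mono-silylated diol
Product: 30 16-[(tert-butyldimethylsilyl)oxy]hexadecanal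
Conditions: TEMPO (cat.), PhI(OAc)2, CH2Cl2, 23 °C
Reagents that add atoms: none
Why: TEMPO‑catalysed oxidation of the primary alcohol with PhI(OAc)2 as terminal oxidant (oxoammonium oxidation) stops at the aldehyde and leaves the silyl ether intact.

**Step 16**
Reactants: 27 phosphonium bromide; 30 aldehyde
Product: 32 (16Z)-32-[(tert-butyldimethylsilyl)oxy]dotriacont-16-enoic acid, via phosphonium ylide carboxylate 31 (not isolated)
Conditions: NaN(SiMe3)2 (2.1 equiv), THF, 0 °C; 30, −78 → 23 °C; 1 M HCl
Reagents that add atoms: none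
Why: Wittig olefination of the carboxylate ylide 31 with the aldehyde joins the two C16 halves at C16=C17; the alkene geometry (expected mainly Z) is irrelevant because it is hydrogenated in step 17.

**Step 17**
Reactants: 32 alkenoic acid
Product: 33 32-[(tert-butyldimethylsilyl)oxy]dotriacontanoic acid
Conditions: H2 (1 atm), Pd/C, EtOAc, 23 °C
Reagents that add atoms: none
Why: Heterogeneous catalytic hydrogenation saturates the isolated alkene without touching the carboxylic acid or, in ethyl acetate, the silyl ether.

**Step 18**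
Reactants: 25 allylic alcohol; 33 protected hydroxy acid
Product: 34 (3R,5S,9R,10S,13E)-3-[(tert-butyldimethylsilyl)oxy]labda-7,13-dien-15-yl 32-[(tert-butyldimethylsilyl)oxy]dotriacontanoate
Conditions: DCC, DMAP (cat.), CH2Cl2, 0 → 23 °C
Reagents that add atoms: none
Why: Steglich esterification (carbodiimide activation with DMAP acyl transfer) of the primary allylic alcohol; O3 and the ω‑oxygen are silylated, so no chemoselectivity issue arises and no stereocentre is touched.

**Step 19**
Reactants: 34 bis-silyl ester
Product: 35 (3R,5S,9R,10S,13E)-3-hydroxylabda-7,13-dien-15-yl 32-hydroxydotriacontanoate (target, CNP0253650.1)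
Conditions: HF·pyridine, pyridine/THF, 0 → 23 °C
Reagents that add atoms: none
Why: Fluoride‑mediated cleavage of both tert‑butyldimethylsilyl ethers with buffered HF·pyridine, conditions under which the allylic ester and the trisubstituted alkenes should survive.

**Compound list**
1 | (S)-(+)-carvone, (5S)-2-methyl-5-(prop-1-en-2-yl)cyclohex-2-en-1-one | CC1=CC[C@@H](CC1=O)C(C)=C | starting material
2 | lithium cross-conjugated dienolate of 1 | CC1=CC[C@@H](C=C1O[Li])C(C)=C | intermediate
3 | 6-methylcarvone, (5S)-2,6-dimethyl-5-(prop-1-en-2-yl)cyclohex-2-en-1-one, both C6 epimers | CC1=CC[C@@H](C(C)C1=O)C(C)=C | intermediate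
4 | methyl 2-methylpropanoate | CC(C)C(=O)OC | starting material
5 | methyl acrylate | C=CC(=O)OC | starting material
6 | lithium 1-methoxy-2-methylprop-1-en-1-olate | CC(C)=C(OC)O[Li] | intermediate
7 | lithium enolate (O–C9, C9=C10) of the 1,4-adduct; C(CH3)2CO2CH3 on C5 trans to the C7 isopropenyl | CC1[C@@H](C(C)=C)C[C@H](C(C)(C)C(=O)OC)C(C)=C1O[Li] | intermediate
8 | lithium ester enolate of the Michael–Michael adduct; C10 carries CH3 and the CH2CH=C(OCH3)OLi arm trans to the C5 substituent | CC1[C@@H](C(C)=C)C[C@H](C(C)(C)C(=O)OC)[C@@](C)(CC=C(OC)O[Li])C1=O | intermediate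
9 | methyl 7-isopropenyl-4,4,8,10-tetramethyl-3,9-dioxo-trans-decalin-2-carboxylate | CC1[C@@H](C(C)=C)C[C@@H]2C(C)(C)C(=O)C(C(=O)OC)C[C@@]2(C)C1=O | intermediate
10 | 7-isopropenyl-4,4,8,10-tetramethyl-trans-decalin-3,9-dione | CC1[C@@H](C(C)=C)C[C@@H]2C(C)(C)C(=O)CC[C@@]2(C)C1=O | intermediate
11 | 3-hydroxy-7-isopropenyl-4,4,8,10-tetramethyl-trans-decalin-9-one, OH cis to CH3-10 | CC1[C@@H](C(C)=C)C[C@@H]2C(C)(C)[C@H](O)CC[C@@]2(C)C1=O | intermediate
12 | tert-butyldimethylsilyl ether of 11 | CC1[C@@H](C(C)=C)C[C@@H]2C(C)(C)[C@H](O[Si](C)(C)C(C)(C)C)CC[C@@]2(C)C1=O | intermediate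
13 | α-methoxy hydroperoxide, C7–C(CH3)(OCH3)OOH | CC1[C@@H](C(C)(OC)OO)C[C@@H]2C(C)(C)[C@H](O[Si](C)(C)C(C)(C)C)CC[C@@]2(C)C1=O | intermediate
14 | 3-[(tert-butyldimethylsilyl)oxy]-4,4,8,10-tetramethyl-trans-decal-7-en-9-one | CC1=CC[C@@H]2C(C)(C)[C@H](O[Si](C)(C)C(C)(C)C)CC[C@@]2(C)C1=O | intermediate
15 | (4-bromobut-1-yn-1-yl)trimethylsilane | C[Si](C)(C)C#CCCBr | starting material
16 | [4-(trimethylsilyl)but-3-yn-1-yl]magnesium bromide | C[Si](C)(C)C#CCC[Mg]Br | intermediate
17 | tertiary allylic alcohol, 9-hydroxy-9-[4-(trimethylsilyl)but-3-yn-1-yl] adduct of 14, C9 undefined | CC1=CC[C@@H]2C(C)(C)[C@H](O[Si](C)(C)C(C)(C)C)CC[C@@]2(C)C1(O)CCC#C[Si](C)(C)C | intermediate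
18 | 3-[(tert-butyldimethylsilyl)oxy]-4,4,8,10-tetramethyl-9-[4-(trimethylsilyl)but-3-yn-1-yl]-trans-decal-8-en-7-one | O=C1C[C@@H]2C(C)(C)[C@H](O[Si](C)(C)C(C)(C)C)CC[C@@]2(C)C(CCC#C[Si](C)(C)C)=C1C | intermediate
19 | decal-8-en-7-ol from 18, 7-OH cis to CH3-10 | O[C@@H]1C[C@@H]2C(C)(C)[C@H](O[Si](C)(C)C(C)(C)C)CC[C@@]2(C)C(CCC#C[Si](C)(C)C)=C1C | intermediate
20 | N-(decal-8-en-7-yl)-N-(2-nitrobenzenesulfonyl)hydrazine, N on C7 trans to CH3-10 | NN([C@H]1C[C@@H]2C(C)(C)[C@H](O[Si](C)(C)C(C)(C)C)CC[C@@]2(C)C(CCC#C[Si](C)(C)C)=C1C)S(=O)(=O)c1ccccc1[N+](=O)[O-] | intermediate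
21 | allylic diazene, HN=N on C7 trans to CH3-10 | N=N[C@H]1C[C@@H]2C(C)(C)[C@H](O[Si](C)(C)C(C)(C)C)CC[C@@]2(C)C(CCC#C[Si](C)(C)C)=C1C | intermediate
22 | 3-[(tert-butyldimethylsilyl)oxy]-4,4,8,10-tetramethyl-9-[4-(trimethylsilyl)but-3-yn-1-yl]-trans-decal-7-ene, H-9 trans to CH3-10 | CC1=CC[C@@H]2C(C)(C)[C@H](O[Si](C)(C)C(C)(C)C)CC[C@@]2(C)[C@@H]1CCC#C[Si](C)(C)C | intermediate
23 | 9-(but-3-yn-1-yl) analogue of 22 (terminal alkyne) | CC1=CC[C@@H]2C(C)(C)[C@H](O[Si](C)(C)C(C)(C)C)CC[C@@]2(C)[C@@H]1CCC#C | intermediate
24 | (E)-alkenyldimethylalane, Al on C14 | CC1=CC[C@@H]2C(C)(C)[C@H](O[Si](C)(C)C(C)(C)C)CC[C@@]2(C)[C@@H]1CC/C(C)=C/[Al](C)C | intermediate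
25 | (3R,5S,9R,10S,13E)-3-[(tert-butyldimethylsilyl)oxy]labda-7,13-dien-15-ol | CC1=CC[C@@H]2C(C)(C)[C@H](O[Si](C)(C)C(C)(C)C)CC[C@@]2(C)[C@@H]1CC/C(C)=C/CO | intermediate
26 | 16-bromohexadecanoic acid | OC(=O)CCCCCCCCCCCCCCCBr | starting material
27 | (15-carboxypentadecyl)triphenylphosphonium bromide | OC(=O)CCCCCCCCCCCCCCC[P+](c1ccccc1)(c1ccccc1)c1ccccc1.[Br-] | intermediate
28 | hexadecane-1,16-diol | OCCCCCCCCCCCCCCCCO | starting material
29 | 16-[(tert-butyldimethylsilyl)oxy]hexadecan-1-ol | OCCCCCCCCCCCCCCCCO[Si](C)(C)C(C)(C)C | intermediate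
30 | 16-[(tert-butyldimethylsilyl)oxy]hexadecanal | O=CCCCCCCCCCCCCCCCO[Si](C)(C)C(C)(C)C | intermediate
31 | sodium 16-(triphenylphosphoranylidene)hexadecanoate | [Na+].[O-]C(=O)CCCCCCCCCCCCCCC=P(c1ccccc1)(c1ccccc1)c1ccccc1 | intermediate
32 | (16Z)-32-[(tert-butyldimethylsilyl)oxy]dotriacont-16-enoic acid | OC(=O)CCCCCCCCCCCCCC/C=C\CCCCCCCCCCCCCCCO[Si](C)(C)C(C)(C)C | intermediate
33 | 32-[(tert-butyldimethylsilyl)oxy]dotriacontanoic acid | OC(=O)CCCCCCCCCCCCCCCCCCCCCCCCCCCCCCCO[Si](C)(C)C(C)(C)C | intermediate
34 | (3R,5S,9R,10S,13E)-3-[(tert-butyldimethylsilyl)oxy]labda-7,13-dien-15-yl 32-[(tert-butyldimethylsilyl)oxy]dotriacontanoate | CC1=CC[C@@H]2C(C)(C)[C@H](O[Si](C)(C)C(C)(C)C)CC[C@@]2(C)[C@@H]1CC/C(C)=C/COC(=O)CCCCCCCCCCCCCCCCCCCCCCCCCCCCCCCO[Si](C)(C)C(C)(C)C | intermediate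
35 | (3R,5S,9R,10S,13E)-3-hydroxylabda-7,13-dien-15-yl 32-hydroxydotriacontanoate | CC1=CC[C@@H]2C(C)(C)[C@H](O)CC[C@@]2(C)[C@@H]1CC/C(C)=C/COC(=O)CCCCCCCCCCCCCCCCCCCCCCCCCCCCCCCO | target

**Step count and risks**
Total step count: 19 (steps 1–12 terpene alcohol, steps 13–17 hydroxy acid, steps 18–19 union and deprotection). Longest linear sequence: 14 steps (1–12, 18, 19) from (S)-carvone.

Most likely to fail, first: step 2. The ester enolate may add 1,2 or act as a base instead of adding 1,4; the enolate of 7 may lose its position by proton transfer; or the acrylate may oligomerise anionically before the hindered Dieckmann closure. The fallback sets out from 3 and builds the same three bonds stepwise. Mukaiyama–Michael addition of 1-methoxy-2-methyl-1-(trimethylsilyloxy)prop-1-ene (Ph3CClO4 cat., CH2Cl2, −78 °C) should give the trimethylsilyl enol ether F1, with C4–C5 formed anti to the isopropenyl group. Fluoride‑promoted regiospecific allylation (Bu4N[Ph3SiF2], allyl iodide, THF) then gives the C10‑allyl keto ester F2, an SN2 route to this quaternary centre with close precedent in carvone chemistry. Selective hydroboration of the monosubstituted alkene with disiamylborane and oxidation (H2O2, NaOH) gives the primary alcohol F3. TEMPO/PhI(OAc)2 in wet MeCN gives the acid F4, and Me3SiCHN2 gives the keto diester F5, which is the protonated form of 8. A separate Dieckmann condensation (KOtBu, THF) comes back to the route at 9.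

Second: step 7. The hindered C9 carbonyl may not be attacked, or the reagent may deprotonate the γ‑position instead. The fallback sets out from 14 and homologates C9 by one carbon first. Wittig methylenation (Ph3PCH3Br, KOtBu, toluene, 90 °C) should give the diene F6. 9‑Borabicyclo[3.3.1]nonane adds to the exocyclic methylene from the face opposite to the C10 methyl, and oxidation (H2O2, NaOH) gives the homoallylic alcohol F7 with C9 already in the target configuration. I2/PPh3/imidazole gives the primary iodide F8. Alkylation of 3-lithio-1-(trimethylsilyl)propyne (from trimethyl(prop-1-yn-1-yl)silane and n-BuLi, THF/DMPU) with F8 comes back to the route at 22, bypassing steps 7–10.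

Third: step 9. Facial selectivity of hydride delivery to C7 may be poor or reversed, which would be copied into C9 by the stereospecific step 10. The fallback sets out from 18 and uses a transposition that retains, instead of inverts, the C7 configuration for the other epimer. The epimeric alcohol F9 (OH trans to the C10 methyl) is converted into its methyl carbonate F10 (ClCO2Me, pyridine). Pd(PPh3)4‑catalysed allylic substitution with N-isopropylidene-N′-(2-nitrobenzenesulfonyl)hydrazine should proceed with net retention at the less hindered C7 terminus to give the hydrazone F11. Mild hydrolysis (CF3CH2OH/H2O) comes back to the route at 20, which collapses to 22 as in step 10. Either C7 epimer can thus be funnelled into 22 by choosing the inverting or the retaining sequence.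

**Further compounds**
F1 | step 2 | trimethylsilyl enol ether (O–C9, C9=C10) of the Mukaiyama–Michael adduct | CC1[C@@H](C(C)=C)C[C@H](C(C)(C)C(=O)OC)C(C)=C1O[Si](C)(C)C
F2 | step 2 | C10-allyl keto ester, allyl trans to the C5 substituent | CC1[C@@H](C(C)=C)C[C@H](C(C)(C)C(=O)OC)[C@@](C)(CC=C)C1=O
F3 | step 2 | C10-(3-hydroxypropyl) keto ester | CC1[C@@H](C(C)=C)C[C@H](C(C)(C)C(=O)OC)[C@@](C)(CCCO)C1=O
F4 | step 2 | C10-(2-carboxyethyl) keto ester | CC1[C@@H](C(C)=C)C[C@H](C(C)(C)C(=O)OC)[C@@](C)(CCC(=O)O)C1=O
F5 | step 2 | keto diester, protonated form of 8 | CC1[C@@H](C(C)=C)C[C@H](C(C)(C)C(=O)OC)[C@@](C)(CCC(=O)OC)C1=O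
F6 | step 7 | 9-methylene-decal-7-ene (diene) from 14 | CC1=CC[C@@H]2C(C)(C)[C@H](O[Si](C)(C)C(C)(C)C)CC[C@@]2(C)C1=C
F7 | step 7 | 9-(hydroxymethyl)-decal-7-ene, H-9 trans to CH3-10 | CC1=CC[C@@H]2C(C)(C)[C@H](O[Si](C)(C)C(C)(C)C)CC[C@@]2(C)[C@@H]1CO
F8 | step 7 | 9-(iodomethyl)-decal-7-ene | CC1=CC[C@@H]2C(C)(C)[C@H](O[Si](C)(C)C(C)(C)C)CC[C@@]2(C)[C@@H]1CI
F9 | step 9 | C7 epimer of 19, OH trans to CH3-10 | O[C@H]1C[C@@H]2C(C)(C)[C@H](O[Si](C)(C)C(C)(C)C)CC[C@@]2(C)C(CCC#C[Si](C)(C)C)=C1C
F10 | step 9 | methyl carbonate of F9 | COC(=O)O[C@H]1C[C@@H]2C(C)(C)[C@H](O[Si](C)(C)C(C)(C)C)CC[C@@]2(C)C(CCC#C[Si](C)(C)C)=C1C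
F11 | step 9 | N-allyl N′-isopropylidene 2-nitrobenzenesulfonylhydrazide, N on C7 trans to CH3-10 | CC(C)=NN([C@H]1C[C@@H]2C(C)(C)[C@H](O[Si](C)(C)C(C)(C)C)CC[C@@]2(C)C(CCC#C[Si](C)(C)C)=C1C)S(=O)(=O)c1ccccc1[N+](=O)[O-]
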